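Take the north run and divide one rate by another. Between 23 s and 70 s it turns 0.00311 s⁻¹ of its J charge each second. Between 93 s and 140 s it turns 0.00404 s⁻¹. That quotient, 0.768, is the drift ratio, the early rate over the late rate of one flask.

| setting | north | east | north-west | south | south-east |
|---|---|---|---|---|---|
| J | 0.500 M | 0.250 M | 0.250 M | 0.500 M | 0.500 M |
| G | 1.50 M | 1.25 M | 1.50 M | 3.00 M | 1.50 M |
| Z | 0.0500 M | 0.0500 M | 0.0500 M | 0.0500 M | 0.200 M |
| time |  |  |  |  | 140 s |

| run | time / s | [Q] / M |
|---|---|---|
| north run | 23 | 0.015 |
| north run | 47 | 0.047 |
| north run | 70 | 0.088 |
| north run | 93 | 0.131 |
| north run | 120 | 0.193 |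
| north run | 140 | 0.226 |
| east run | 23 | 0.009 |
| east run | 47 | 0.029 |
| east run | 70 | 0.065 |
| east run | 93 | 0.080 |
| east run | 120 | 0.112 |
| east run | 140 | 0.133 |
| north-west run | 23 | 0.013 |
| north-west run | 47 | 0.039 |
| north-west run | 70 | 0.062 |
| north-west run | 93 | 0.095 |
| north-west run | 120 | 0.135 |
| north-west run | 140 | 0.156 |
| south run | 23 | 0.054 |
| south run | 47 | 0.146 |
| south run | 70 | 0.232 |
| south run | 93 | 0.308 |
| south run | 120 | 0.391 |
| south run | 140 | 0.423 |

(each reading ± 0.004 M)

- the exponent of [J] in the starting rate at the charge of the north run (at the point where two percent of the J have become Q) (one fixed amount of Q, the same in the runs compared)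
- the exponent of [G] in the starting rate at the charge of the north run (at the point where two percent of the J have become Q)
- the east run starts with 0.250 M less of J and of G than the north run, and with no Q. Compared where both hold the same amount of J, once fifteen percent of what the east run was charged with has turned into Q, is the east run faster, slower or alike (within a tenth)?
- Q in the south-east run at 140 s, as a share of the J charged

- Overall: J + G -> Q, with Z as catalyst.
- Constant volume, constant temperature.
- A reading of a species includes what of it is bound.
- "The second partner" is G.
- An order is taken over about fifteen percent of the charge, up and down.

*What is odd about that ratio?* It lies below one. J is being used up, yet the late rate of the north run is higher than its early rate. That is an induction period. So a rate depends on the age of the flask as well as on what it holds.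

*How firm is it?* The scatter of the readings puts about 0.0751 on it.

*Use it. Where is the east run at the point asked?* It has turned 11.6% of its charge at 47 s and 26.0% at 70 s. So it passes 15% between those readings, inside the north run's early window.

*And the north run, at the same J?* It has turned more than 50.0% of its charge there, so it is old. The east run is young and the north run is old, with equal J and equal G. But the north run's early window holds more J and G than its late window, so the drift ratio mixes age with consumption. With J and G equal, I expect the rate of the east run over that of the north run to lie at or below the drift ratio.

*The weak spot?* The north run's last reading shows 45.2% turned, so that point lies beyond the readings. I let the late rate stand in for it, and that is an assumption.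

*Your answer?* Alike needs at least 0.900. The drift ratio is lower, though by little more than its scatter. I say slower.

*And the forecast?* It gives a J order of 0.4 (0.2 to 0.6) and a G order of 1.2 (0.85 to 1.7). It says the east run is slower, and it puts the south-east run at 90% (70% to 98%). Its rule is “Orders must therefore be compared at equal Q, not equal time.”

    Rx + J ⇌ ZJ, settled at all times (6.010 M⁻¹)
    ZJ + G → Q + Rx (0.06170 M⁻¹ s⁻¹)
    Z + G → Rx + G (0.01920 M⁻¹ s⁻¹)
    2 J ⇌ J2, settled at all times (3.570 M⁻¹)

The flask gives a J order of 0.18 and a G order of 1.0, the east run slower, and 93.8% of the J charged as Q in the south-east run at 140 s. Held against the north run at the point asked, the rate ratio for the east run is 0.74, lower than the drift ratio of 0.768. Taken earlier, where 2% of the north run's J has turned, the north run's rate is 0.00202 s⁻¹ as a share of its charge, which over its late rate gives 0.500.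

(The numbers in the tables stem from a simulated flask with constants of no real substance, and the scatter is random.)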